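(The data stem from a simulated flask with constants of no real substance, and the scatter is random.)

At late times the choice for the next run is a choice of charge: does the 0.100 M of partner in delta put the isomer of the product ahead of the substrate by 40 min, or does that take the 0.200 M of gamma?

| flask | substrate | partner | remark | time |
|---|---|---|---|---|
| birch | 0.075 M | 0.10 M | run made earlier |  |
| maple | 0.10 M | 0.10 M | run made earlier |  |
| gamma | 0.050 M | 0.200 M |  | 40 min |
| delta | 0.050 M | 0.100 M |  | 40 min |

| run | time / min | target / % | substrate / % | isomer of the product / % | open intermediate / % |
|---|---|---|---|---|---|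
| birch | 3.00 | 1.5 | 68.0 | 0 | 28.1 |
| birch | 6.00 | 4.6 | 63.0 | 2.5 | 29.5 |
| birch | 10.0 | 4.0 | 60.4 | 4.4 | 31.6 |
| birch | 15.0 | 6.8 | 55.6 | 7.5 | 28.7 |
| birch | 20.0 | 6.6 | 54.1 | 11.7 | 26.8 |
| birch | 25.0 | 6.1 | 54.4 | 15.3 | 26.6 |
| maple | 2.00 | 0 | 75.0 | 0 | 24.4 |
| maple | 3.00 | 1.4 | 69.8 | 2.1 | 28.6 |
| maple | 4.00 | 2.5 | 68.6 | 0.5 | 30.7 |
| maple | 6.00 | 1.3 | 64.5 | 1.5 | 32.2 |
| maple | 10.0 | 6.1 | 60.3 | 5.3 | 30.0 |
| maple | 15.0 | 4.3 | 58.7 | 7.7 | 29.2 |
| maple | 25.0 | 5.6 | 52.0 | 13.6 | 26.2 |

(readings scatter by 1 percentage point)

- which of these there is most of at the end, counted by the substrate in it, gamma (isomer of the product / substrate / open intermediate / target)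
- which of these there is most of at the end, counted by the substrate in it, delta (isomer of the product / substrate / open intermediate / target)
- how much there is at the end of the one of these that leads, in percent of the substrate charged: gamma
- how much there is at the end of the one of these that leads, in percent of the substrate charged: delta

1. Call conversion C the fraction of the charge standing as target plus isomer of the product. In the birch and maple readings at 25.0 min, taken together, substrate holds a share f = 0.668 of the unconverted pool of substrate plus open intermediate. The isomer holds a share φ = 0.712 of C. Each reading scatters by 1 percentage point.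

2. With both shares held, the isomer stands at φ times C and the substrate at f times the unconverted rest, so time drops out. The isomer leads once C passes the crossover conversion, f/(f+φ) = 0.484.

3. Averaged over birch and maple, C rose from 0.0990 at 10.0 min to 0.203 at 25.0 min. A straight line carries this to 0.307 at 40 min. Delta has the same partner charge, and this is less than the crossover, so delta stays with the substrate, at 0.463 of the charge.

4. Both runs used one partner charge, so the partner's effect is an assumption. If C follows partner in proportion, gamma, with twice the partner, reaches 0.614. That is past the crossover, which puts the isomer at 0.437. So the larger charge is the one to make.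

5. The forecast names the same leaders at slightly lower amounts: isomer of the product at 43% in gamma, of which it says “this is less certain”, and substrate at 45% in delta.

Gamma ends with isomer of the product leading at 38.4%, and delta with substrate leading at 45.3%.

    partner → second intermediate (k = 0.00548 s⁻¹)
    open intermediate + second intermediate → target (k = 0.0133 M⁻¹ s⁻¹)
    partner → decomposed reagent (k = 0.00577 s⁻¹)
    substrate ⇌ open intermediate (K = 0.511, k = 0.00382 s⁻¹)
    target ⇌ isomer of the product (K = 2.83, k = 0.00480 s⁻¹)

Conversion stands at 54.2% in gamma, above the crossover 0.484, and at 32.4% in delta, below it. In gamma at 40 min the free partner is gone, with 0% of its charge left against 31% of the substrate, but 0.0703 M of second intermediate still stands. The flask like delta but with 0.25 M of partner reaches a conversion of 62.2%, also past the crossover. There φ gives 0.443, and the flask holds 44.2% of its charge as isomer of the product.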